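## The problem

Glyinflanin C 14 is an unsymmetrical dibenzoylmethane in which a three-carbon 1,3-dicarbonyl chain joins ring A, a 4-hydroxy-3-prenylphenyl group, to C6 of a 7-hydroxy-2,2-dimethyl-2H-chromene, whose benzene ring is called ring B and whose pyran ring is called ring C here. The molecule has no stereocentre, so nothing has to be controlled but regiochemistry and chemoselectivity. Ring C must be fused to the resorcinol-type ring B in the linear sense, whereas the usual chromene annulations of 2,4-dihydroxyaryl carbonyl compounds close at the carbon between the two oxygens and give the angular isomer. On ring A the prenyl group has to go on carbon, ortho to the hydroxyl and without allylic transposition, in competition with O-alkylation, and the chain has to be made by a crossed carbon–carbon bond formation between one ring A and one ring B carbonyl partner. Several groups will not survive rough treatment: the prenyl group next to a free phenol cyclises to a chroman in strong acid, the styrene-like C3=C4 bond of the chromene is sensitive to acid, electrophilic oxidants and hydrogenation, the ortho-hydroxy-1,3-diketone dehydrates to a flavone in hot acid and suffers retro-Claisen cleavage in hot alkali, and the free phenols are easily oxidised. The feature that makes the key step possible is the substitution pattern of ring B: C4 is attached at C4a, para to the C7 hydroxyl, and O1 sits on C8a, para to C6, which carries the chain. C4a and C6 are therefore two carbon-bearing positions, each ortho to one oxygen and para to the other, interchanged by a mirror plane through C5 and C8. This is the pattern of the C2v-symmetric 4,6-dihydroxyisophthalaldehyde 1, in which either formyl/hydroxyl pair can become ring C while the other remains as the anchor for the chain.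

## Retrosynthesis

**14 from 13.** The last cut is at the two phenolic O–CH2 bonds: 14 is taken back to its bis(methoxymethyl) ether 13. Both phenols must be masked while the chain is built with a lithium enolate and an oxidant. Hydrogenolytic groups are ruled out by the two alkenes, and a silyl ether on ring B would migrate to the neighbouring benzylic alkoxide of the aldol step. An acetal stays in place and both acetals can leave in one operation. The forward step needs acid mild enough to spare the prenylphenol, the chromene and the ortho-hydroxy diketone.

**13 from 12, and 12 from 6 and 10.** The chain is cut between the central methylene and the carbonyl carbon on ring B, at the aldol oxidation level. Diketone 13 goes back to β-hydroxy ketone 12, and 12 to chromene aldehyde 6 and methyl ketone 10. The neighbouring cut on the ring A side would need ring B as a methyl ketone and ring A as an acyl donor. A Claisen condensation at the acid level would need an extra oxidation of the ring B partner and a second equivalent of enolate. The aldol cut is preferred because the key step delivers ring B as an aldehyde. It divides the target into two pieces of similar size. The forward sequence needs a crossed aldol addition without dehydration and an oxidation that leaves two alkenes alone.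

**6 from 5, and 5 from 1 and 2.** Aldehyde 6 is the methoxymethyl ether of 5. In 5 the pyran is cut at C4–C3 and O1–C2, which leads to dialdehyde 1 and (2-methylprop-1-en-1-yl)boronic acid 2. Cuts at C4a–C4 (propargyl ether rearrangement or enal condensation on a resorcinol) make a bond to a ring CH and must choose between the two ring positions ortho to the reacting oxygen, one of which lies between the two oxygens. For 2,4-dihydroxyaryl carbonyl compounds that choice normally falls on the angular position. The C4–C3 cut stores the regiochemical information in a formyl group that is already in place, and because 1 is symmetric it does not matter which formyl group reacts. The bicyclic aldehyde is reduced to a purchasable benzene and a four-carbon boronic acid. The forward reaction must stop after one annulation.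

**10 from 9, and 9 from 7 and 8.** Ketone 10 is the methoxymethyl ether of 9. Compound 9 is cut at the aryl–CH2 bond ortho to the hydroxyl, giving 4'-hydroxyacetophenone 7 and prenyl bromide 8. A sigmatropic route through a tertiary allyl ether is more selective but one step longer. A cross-coupling route needs a halogenated ketone and an allyl metal with its own α/γ problem. The direct cut uses two commodity chemicals in one step. The forward reaction must favour C- over O-alkylation.

## Roads not taken

Alternative 1: Ring A would be built from acyclic pieces. Methyl coumalate A2 and the prenyl-substituted siloxyalkyne A3 would combine in an inverse-demand Diels–Alder reaction, and decarboxylative cycloreversion of the bridged adduct would give benzoate A1.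

- Merit: the polarity of the cycloaddition fixes prenyl and oxygen as neighbours, both correctly placed relative to the ester, without any C- versus O-alkylation issue. In this respect it is better than step 3 of the chosen route.
- Weak points: it spends its key step on the simpler ring, which is one alkylation away from 7. The ynol ether A3 is sensitive and needs several steps of its own. The ester A1 fits only a Claisen-type chain closure, which changes the role required of ring B. The linear chromene, which is the real positional problem, is not addressed.
- Comparison: the chosen plan accepts a less selective one-step prenylation, backed by a sigmatropic fallback, and uses its key step on the linear fusion of ring C.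

Alternative 2: Both side-chain features would be installed in one late thermal operation. The bis-ether A5 carries a 1,1-dimethylallyl ether on ring A, a 1,1-dimethylpropargyl ether on ring B and an iodine atom at the position between the two ring B oxygens. Heating in a high-boiling aniline solvent would give 8-iodoglyinflanin C A4 by an aromatic Claisen rearrangement on ring A and a propargyl Claisen rearrangement, 1,5-hydrogen shift and oxa-6π closure on ring B.

- Merits: one step forms the aryl–CH2 bond and ring C, both by clean sigmatropic processes. There is no statistical desymmetrisation, which is an advantage over the chosen key step.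
- Weak points: the linear closure depends entirely on the iodine blocking group. It has to be introduced regioselectively and removed reductively from A4 at the end beside two alkenes and an enolisable diketone. The two acid-labile tertiary ethers of A5 must be carried through the chain assembly. In A5 and A4 a free ortho-hydroxy diketone is exposed to temperatures near 200 °C, where cyclodehydration threatens.
- Comparison: the chosen plan obtains the linear fusion from symmetry without a blocking group, keeps every step at or below 90 °C and needs no final dehalogenation. It is less elegant in the late stage and has to manage mono- versus double annulation.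

Alternative 3: The diketone would be made in one three-component step. The iodochromene A7, carbon monoxide A9 and the sodium enolate of ketone A8 (identical with 10) would couple under Pd(dba)2 and Xantphos to give the bis(methoxymethyl) ether A6 (identical with 13).

- Merits: both bonds to the ring B carbonyl carbon form at the correct oxidation level in a single convergent step. This is one step shorter than the aldol and oxidation pair, and in chain building it is the better plan.
- Weak points: A7 must itself be made with linear regiochemistry, by iodinating a 7-oxygenated chromene at C6 and not C8 or by annulating an iodoresorcinol, so the main positional problem is only moved. The aryl iodide A7 is electron-rich and ortho-substituted. The acidic product A6 consumes a second equivalent of enolate. The toxic gas A9 must be handled.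
- Comparison: the end game through A6 is the same as in the chosen route. The chosen plan sets against the extra step a key reaction that makes the linear chromene and the chain anchor together from a symmetric, purchasable arene.

Key step: step 1

Assumption: the target is drawn as its diketo tautomer; the chelated keto–enol form expected to dominate in solution is the same compound.

## Route

Step 1
Reactants: 1 4,6-dihydroxyisophthalaldehyde; 2 (2-methylprop-1-en-1-yl)boronic acid
Product: 5 7-hydroxy-2,2-dimethyl-2H-chromene-6-carbaldehyde, via Petasis aminophenol 3 (not isolated), via ortho-quinone methide 4 (not isolated)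
Conditions: Bn2NH (20 mol%), 1,4-dioxane, 90 °C; 2 limiting, 1 in twofold excess (recovered)
Reagents that add atoms: none
Why: Amine-catalysed Petasis borono-Mannich reaction of a salicylaldehyde followed by cyclisation, the known catalytic route from salicylaldehydes and alkenylboronic acids to 2H-chromenes. Dibenzylamine condenses with one formyl group of 1 to an iminium ion, the neighbouring phenol binds 2 as a boronate, and the 2-methylprop-1-enyl group migrates from boron to the iminium carbon within this complex, forming C4–C3 and giving aminophenol 3. At 90 °C the ortho-hydroxybenzylic amine is expelled from 3 to give ortho-quinone methide 4, a 1-oxatriene that closes by thermal oxa-6π electrocyclisation (six-membered ring, O1–C2 bond) and restores the aromatic ring, while the amine is released for the next turnover. No stereocentre is created in 5: the carbon stereocentre of 3 is racemic and is erased on elimination, and C2 carries two methyl groups. Linear fusion is not a matter of selectivity, because the two formyl/hydroxyl pairs of 1 are homotopic and the C–C bond forms at a former formyl carbon, never at a ring CH. The selectivity the step does need is mono- over double annulation; it is secured by keeping 2 limiting against an excess of 1, and it should be helped by the loss of an electron-withdrawing formyl group on going from 1 to 5, which makes the remaining aldehyde of 5 the poorer iminium precursor. The second formyl group stays on C6 for the chain.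

Step 2
Reactants: 5 7-hydroxy-2,2-dimethyl-2H-chromene-6-carbaldehyde
Product: 6 7-(methoxymethoxy)-2,2-dimethyl-2H-chromene-6-carbaldehyde
Conditions: MOMCl, i-Pr2NEt, CH2Cl2, 0 °C → rt
Reagents that add atoms: chloromethyl methyl ether (MOMCl), COCCl
Why: Methoxymethyl ether formation by O-alkylation of the only phenol under amine base; aldehyde and chromene are inert to these conditions. The acetal is chosen because, unlike a silyl ether, it cannot migrate to the benzylic alkoxide formed in step 5.

Step 3
Reactants: 7 4'-hydroxyacetophenone; 8 prenyl bromide (1-bromo-3-methylbut-2-ene)
Product: 9 1-[4-hydroxy-3-(3-methylbut-2-en-1-yl)phenyl]ethan-1-one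
Conditions: KOH (10% aq.), rt
Reagents that add atoms: none
Why: Direct ortho C-alkylation of an ambident phenoxide with an allylic bromide in water, where hydrogen bonding to the phenoxide oxygen holds back O-alkylation; the para position is blocked by the acetyl group and SN2 attack at the primary carbon keeps the prenyl group unrearranged. O-prenyl ether and doubly alkylated material are expected as by-products and should be removable by base extraction of phenol 9 and chromatography.

Step 4
Reactants: 9 1-[4-hydroxy-3-(3-methylbut-2-en-1-yl)phenyl]ethan-1-one
Product: 10 1-[4-(methoxymethoxy)-3-(3-methylbut-2-en-1-yl)phenyl]ethan-1-one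
Conditions: MOMCl, i-Pr2NEt, CH2Cl2, 0 °C → rt
Reagents that add atoms: chloromethyl methyl ether (MOMCl), COCCl
Why: Methoxymethyl ether formation at the only phenol; the group has to survive a lithium amide and the periodinane and is later removed together with that of ring B.

Step 5
Reactants: 10 1-[4-(methoxymethoxy)-3-(3-methylbut-2-en-1-yl)phenyl]ethan-1-one; 6 7-(methoxymethoxy)-2,2-dimethyl-2H-chromene-6-carbaldehyde
Product: 12 racemic 3-hydroxy-3-[7-(methoxymethoxy)-2,2-dimethyl-2H-chromen-6-yl]-1-[4-(methoxymethoxy)-3-(3-methylbut-2-en-1-yl)phenyl]propan-1-one, via lithium enolate 11 (not isolated)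
Conditions: LiN(i-Pr)2 (commercial solution), THF, –78 °C; then 6, –78 °C; NH4Cl (aq.) quench at –78 °C
Reagents that add atoms: none
Why: Directed crossed aldol addition: methyl ketone 10 is converted completely into lithium enolate 11 at –78 °C, and aldehyde 6, which has no α-hydrogen, can act only as the acceptor. The single new stereocentre forms as a racemate and is removed in step 6; the cold quench guards against retro-aldol cleavage and dehydration to the chalcone.

Step 6
Reactants: 12 racemic 3-hydroxy-3-[7-(methoxymethoxy)-2,2-dimethyl-2H-chromen-6-yl]-1-[4-(methoxymethoxy)-3-(3-methylbut-2-en-1-yl)phenyl]propan-1-one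
Product: 13 1-[7-(methoxymethoxy)-2,2-dimethyl-2H-chromen-6-yl]-3-[4-(methoxymethoxy)-3-(3-methylbut-2-en-1-yl)phenyl]propane-1,3-dione
Conditions: Dess–Martin periodinane (1.2 equiv), pyridine, CH2Cl2, 0 °C → rt
Reagents that add atoms: none
Why: Dess–Martin oxidation of the secondary benzylic alcohol of a β-hydroxy ketone to the 1,3-diketone, a standard use of this reagent; the prenyl and chromene double bonds and the acetals are not attacked. Pyridine buffering and a small excess of oxidant should avoid elimination and oxidation at the central methylene.

Step 7
Reactants: 13 1-[7-(methoxymethoxy)-2,2-dimethyl-2H-chromen-6-yl]-3-[4-(methoxymethoxy)-3-(3-methylbut-2-en-1-yl)phenyl]propane-1,3-dione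
Product: 14 glyinflanin C, 1-(7-hydroxy-2,2-dimethyl-2H-chromen-6-yl)-3-[4-hydroxy-3-(3-methylbut-2-en-1-yl)phenyl]propane-1,3-dione
Conditions: HCl (3 M aq.), MeOH, rt
Reagents that add atoms: none
Why: Acid-catalysed methanolysis of both methoxymethyl acetals (transacetalisation to dimethoxymethane); the chelated ortho ether should go first and the ring A ether follow. Dilute acid at room temperature is chosen because cyclodehydration to the flavone and cyclisation of the ortho-prenylphenol need hotter or stronger acid.

## Compound list

1 | 4,6-dihydroxyisophthalaldehyde (4,6-dihydroxybenzene-1,3-dicarbaldehyde) | O=Cc1cc(C=O)c(O)cc1O | starting material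
2 | (2-methylprop-1-en-1-yl)boronic acid | CC(C)=CB(O)O | starting material
3 | racemic 5-[1-(dibenzylamino)-3-methylbut-2-en-1-yl]-2,4-dihydroxybenzaldehyde | O=Cc1cc(C(C=C(C)C)N(Cc2ccccc2)Cc2ccccc2)c(O)cc1O | intermediate (not isolated)
4 | 6-hydroxy-3-(3-methylbut-2-en-1-ylidene)-4-oxocyclohexa-1,5-diene-1-carbaldehyde (ortho-quinone methide) | O=CC1=CC(=CC=C(C)C)C(=O)C=C1O | intermediate (not isolated)
5 | 7-hydroxy-2,2-dimethyl-2H-chromene-6-carbaldehyde | O=Cc1cc2c(cc1O)OC(C)(C)C=C2 | intermediate
6 | 7-(methoxymethoxy)-2,2-dimethyl-2H-chromene-6-carbaldehyde | O=Cc1cc2c(cc1OCOC)OC(C)(C)C=C2 | intermediate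
7 | 4'-hydroxyacetophenone | CC(=O)c1ccc(O)cc1 | starting material
8 | prenyl bromide (1-bromo-3-methylbut-2-ene) | CC(C)=CCBr | starting material
9 | 1-[4-hydroxy-3-(3-methylbut-2-en-1-yl)phenyl]ethan-1-one | CC(=O)c1ccc(O)c(CC=C(C)C)c1 | intermediate
10 | 1-[4-(methoxymethoxy)-3-(3-methylbut-2-en-1-yl)phenyl]ethan-1-one | CC(=O)c1ccc(OCOC)c(CC=C(C)C)c1 | intermediate
11 | lithium 1-[4-(methoxymethoxy)-3-(3-methylbut-2-en-1-yl)phenyl]ethen-1-olate | C=C(O[Li])c1ccc(OCOC)c(CC=C(C)C)c1 | intermediate (not isolated)
12 | racemic 3-hydroxy-3-[7-(methoxymethoxy)-2,2-dimethyl-2H-chromen-6-yl]-1-[4-(methoxymethoxy)-3-(3-methylbut-2-en-1-yl)phenyl]propan-1-one | CC(C)=CCc1cc(C(=O)CC(O)c2cc3c(cc2OCOC)OC(C)(C)C=C3)ccc1OCOC | intermediate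
13 | 1-[7-(methoxymethoxy)-2,2-dimethyl-2H-chromen-6-yl]-3-[4-(methoxymethoxy)-3-(3-methylbut-2-en-1-yl)phenyl]propane-1,3-dione | CC(C)=CCc1cc(C(=O)CC(=O)c2cc3c(cc2OCOC)OC(C)(C)C=C3)ccc1OCOC | intermediate
14 | glyinflanin C, 1-(7-hydroxy-2,2-dimethyl-2H-chromen-6-yl)-3-[4-hydroxy-3-(3-methylbut-2-en-1-yl)phenyl]propane-1,3-dione | CC(C)=CCc1cc(C(=O)CC(=O)c2cc3c(cc2O)OC(C)(C)C=C3)ccc1O | target

## Step count and risk

Total step count: 7. Longest linear sequence: 5 steps (steps 1, 2, 5, 6, 7 from 1, or steps 3, 4, 5, 6, 7 from 7).

**Step 1 (key step).** The second formyl/hydroxyl pair of 5 can enter the same catalytic cycle, so double annulation and unreacted 1 may accompany 5. The iminium ion is also fed by two phenolic donors, which may make alkenyl transfer slow. Fallback: setting out from boronic acid 2, the same amine-catalysed annulation is run on commercial 2,4-dihydroxybenzaldehyde F1. It has only one formyl group, so over-annulation is impossible, and the linear orientation is again fixed by the formyl carbon. This should give 2,2-dimethyl-2H-chromen-7-ol F2. Magnesium-mediated ortho-formylation of F2 (MgCl2, Et3N, paraformaldehyde, MeCN, reflux) is expected to enter at C6, the open position ortho to the hydroxyl, rather than at C8 between the two oxygens. The fallback returns to the route at 5.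

**Step 3.** O-Alkylation and a second C-alkylation of the ambident phenoxide compete with the wanted mono-C-prenylation, and hydrolysis of the bromide consumes reagent. Material throughput may therefore be low. Fallback: setting out from 7, O-alkylation at the tertiary terminus with tert-butyl 2-methylbut-3-en-2-yl carbonate and Pd(PPh3)4 (zerovalent palladium) in THF at 0 °C should give 1-[4-(2-methylbut-3-en-2-yloxy)phenyl]ethan-1-one F3. Aromatic Claisen rearrangement of F3 in xylene at about 140 °C delivers the unrearranged ortho-prenyl group and returns to the route at 9.

**Step 5 (with step 6).** The aldol adduct may revert or lose water to the chalcone on quench or on silica, the electron-rich ortho-substituted aldehyde is a slow acceptor, and in step 6 oxidation may continue at the central methylene. Fallback: setting out from 6, Pinnick oxidation (NaClO2, NaH2PO4, 2-methylbut-2-ene, t-BuOH/H2O) should give 7-(methoxymethoxy)-2,2-dimethyl-2H-chromene-6-carboxylic acid F4. 1,1'-Carbonyldiimidazole in THF converts F4 into (1H-imidazol-1-yl)[7-(methoxymethoxy)-2,2-dimethyl-2H-chromen-6-yl]methanone F5. Addition of F5 to two equivalents of lithium enolate 11 at –78 °C is a crossed Claisen C-acylation that gives the diketone directly. The fallback returns to the route at 13 and bypasses both 12 and the oxidation.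

**Step 7.** While the slower ring A acetal is still being cleaved, the liberated ortho-hydroxy diketone may cyclodehydrate to a flavone, the ortho-prenylphenol may cyclise to a chroman, and methanol may add to the chromene double bond. Fallback: allyl ethers replace the acetals, setting out from 5 and 9. Allyl bromide and K2CO3 in DMF should give 7-(allyloxy)-2,2-dimethyl-2H-chromene-6-carbaldehyde F6 from 5 and 1-[4-(allyloxy)-3-(3-methylbut-2-en-1-yl)phenyl]ethan-1-one F7 from 9. Aldol addition of F7 to F6 under the conditions of step 5 should give racemic 3-[7-(allyloxy)-2,2-dimethyl-2H-chromen-6-yl]-3-hydroxy-1-[4-(allyloxy)-3-(3-methylbut-2-en-1-yl)phenyl]propan-1-one F8. Dess–Martin oxidation of F8 should give 1-[7-(allyloxy)-2,2-dimethyl-2H-chromen-6-yl]-3-[4-(allyloxy)-3-(3-methylbut-2-en-1-yl)phenyl]propane-1,3-dione F9. Both allyl groups of F9 are then removed without acid by Pd(PPh3)4 (zerovalent palladium) and excess morpholine in THF at room temperature; the amine intercepts the allyl–palladium intermediate before the diketone can be C-allylated. The fallback returns to the route at 14.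

## Further compounds

F1 | step 1 | 2,4-dihydroxybenzaldehyde | O=Cc1ccc(O)cc1O
F2 | step 1 | 2,2-dimethyl-2H-chromen-7-ol | CC1(C)C=Cc2ccc(O)cc2O1
F3 | step 3 | 1-[4-(2-methylbut-3-en-2-yloxy)phenyl]ethan-1-one | CC(=O)c1ccc(OC(C)(C)C=C)cc1
F4 | step 5 | 7-(methoxymethoxy)-2,2-dimethyl-2H-chromene-6-carboxylic acid | OC(=O)c1cc2c(cc1OCOC)OC(C)(C)C=C2
F5 | step 5 | (1H-imidazol-1-yl)[7-(methoxymethoxy)-2,2-dimethyl-2H-chromen-6-yl]methanone | O=C(c1cc2c(cc1OCOC)OC(C)(C)C=C2)n1ccnc1
F6 | step 7 | 7-(allyloxy)-2,2-dimethyl-2H-chromene-6-carbaldehyde | O=Cc1cc2c(cc1OCC=C)OC(C)(C)C=C2
F7 | step 7 | 1-[4-(allyloxy)-3-(3-methylbut-2-en-1-yl)phenyl]ethan-1-one | CC(=O)c1ccc(OCC=C)c(CC=C(C)C)c1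
F8 | step 7 | racemic 3-[7-(allyloxy)-2,2-dimethyl-2H-chromen-6-yl]-3-hydroxy-1-[4-(allyloxy)-3-(3-methylbut-2-en-1-yl)phenyl]propan-1-one | CC(C)=CCc1cc(C(=O)CC(O)c2cc3c(cc2OCC=C)OC(C)(C)C=C3)ccc1OCC=C
F9 | step 7 | 1-[7-(allyloxy)-2,2-dimethyl-2H-chromen-6-yl]-3-[4-(allyloxy)-3-(3-methylbut-2-en-1-yl)phenyl]propane-1,3-dione | CC(C)=CCc1cc(C(=O)CC(=O)c2cc3c(cc2OCC=C)OC(C)(C)C=C3)ccc1OCC=C
A1 | alternative 1 | methyl 3-(3-methylbut-2-en-1-yl)-4-[(triisopropylsilyl)oxy]benzoate | COC(=O)c1ccc(O[Si](C(C)C)(C(C)C)C(C)C)c(CC=C(C)C)c1
A2 | alternative 1 | methyl coumalate (methyl 2-oxo-2H-pyran-5-carboxylate) | COC(=O)C1=COC(=O)C=C1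
A3 | alternative 1 | triisopropyl[(5-methylhex-4-en-1-yn-1-yl)oxy]silane | CC(C)=CCC#CO[Si](C(C)C)(C(C)C)C(C)C
A4 | alternative 2 | 8-iodoglyinflanin C, 1-(7-hydroxy-8-iodo-2,2-dimethyl-2H-chromen-6-yl)-3-[4-hydroxy-3-(3-methylbut-2-en-1-yl)phenyl]propane-1,3-dione | CC(C)=CCc1cc(C(=O)CC(=O)c2cc3c(c(I)c2O)OC(C)(C)C=C3)ccc1O
A5 | alternative 2 | 1-[2-hydroxy-3-iodo-4-(2-methylbut-3-yn-2-yloxy)phenyl]-3-[4-(2-methylbut-3-en-2-yloxy)phenyl]propane-1,3-dione | C#CC(C)(C)Oc1ccc(C(=O)CC(=O)c2ccc(OC(C)(C)C=C)cc2)c(O)c1I
A6 | alternative 3 | glyinflanin C bis(methoxymethyl) ether (identical with 13) | CC(C)=CCc1cc(C(=O)CC(=O)c2cc3c(cc2OCOC)OC(C)(C)C=C3)ccc1OCOC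
A7 | alternative 3 | 6-iodo-7-(methoxymethoxy)-2,2-dimethyl-2H-chromene | COCOc1cc2c(cc1I)C=CC(C)(C)O2
A8 | alternative 3 | 1-[4-(methoxymethoxy)-3-(3-methylbut-2-en-1-yl)phenyl]ethan-1-one (identical with 10) | CC(=O)c1ccc(OCOC)c(CC=C(C)C)c1
A9 | alternative 3 | carbon monoxide | [C-]#[O+]
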